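**Strategy.** The route rests on cutting the cyclohexane-1,3,5-trione ring of the homoadamantane at its three C(α)–C(=O) bonds. Each of the three α-carbons hangs from one arm (CH2, CMe2, CH2–CH) of the single cage methine, so an open-chain tripodal tris(acid chloride) already holds every carbon of the cage. In one operation, triple dehydrochlorination to a tris-ketene and nucleophile-catalysed head-to-tail cyclotrimerisation should form three C–C bonds, three rings and three stereocentres, all dictated by the methine. The precursor carries only two stereocentres (methine and isopropenyl CH), each set by an auxiliary; bridgehead benzoylation and a peroxidation cascade finish the target.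

Key step: step 13

Remark (structure check): the target SMILES holds a seven-membered 1,2-dioxepane fused to the cage, and the cage trione leaving the key step has two new quaternary centres plus one bridgehead C–H between two carbonyls (not three quaternary centres); the CH2COCl arm that supplies this carbon gives a monoalkylketene, not a dialkylketene.
Remark (precursor): skeleton and both stereocentres of the tris(acid chloride) are kept; it is improved only in how it is made and used (α-epimer mixture, HCl-free formation, a base chosen to spare the one acidic C–H formed on the way) rather than by a blocking group that would cost two steps.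
Remark (assumption): compounds 1, 3, 6, 10, 15, 17, 19 and 27 are taken as commercial.

**Route**

Step 1
Reactants: 1 3,3-dimethylglutaric anhydride
Product: 2 5-tert-butoxy-3,3-dimethyl-5-oxopentanoic acid
Conditions: t-BuOH (3 equiv), DMAP (0.1 equiv), PhMe, 90 °C
Reagents that add atoms: tert-butanol, CC(C)(C)O
Why: DMAP-catalysed alcoholysis of a symmetric cyclic anhydride can give only one half-ester, and the tert-butyl ester later resists hydride and does not lactonise onto the neighbouring alcohol.

Step 2
Reactants: 2 5-tert-butoxy-3,3-dimethyl-5-oxopentanoic acid; 3 (4R)-4-benzyl-1,3-oxazolidin-2-one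
Product: 5 tert-butyl 5-[(4R)-4-benzyl-2-oxo-1,3-oxazolidin-3-yl]-3,3-dimethyl-5-oxopentanoate, via mixed pivalic anhydride 4 (not isolated)
Conditions: PivCl, Et3N, THF, −20 °C; then 3, LiCl, −20 °C → rt
Reagents that add atoms: (4R)-4-benzyl-1,3-oxazolidin-2-one 3, O=C1N[C@H](Cc2ccccc2)CO1
Why: N-acylation of the oxazolidinone through a mixed anhydride should occur at the CH2–C(=O) carbonyl, which is less hindered than the pivaloyl carbonyl.

Step 3
Reactants: 5 tert-butyl 5-[(4R)-4-benzyl-2-oxo-1,3-oxazolidin-3-yl]-3,3-dimethyl-5-oxopentanoate; 6 allyl iodide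
Product: 8 tert-butyl (4R)-4-{[(4R)-4-benzyl-2-oxo-1,3-oxazolidin-3-yl]carbonyl}-3,3-dimethylhept-6-enoate, via sodium enolate 7 (not isolated)
Conditions: NaN(SiMe3)2 (1.1 equiv), THF, −78 °C; allyl iodide (3 equiv), −78 → −45 °C
Reagents that add atoms: allyl iodide 6, C=CCI
Why: Evans asymmetric alkylation, in which the chelated Z-enolate of the imide (enolised selectively over the ester) is allylated on the face opposite the benzyl group, sets the future cage methine with the quaternary carbon already attached.

Step 4
Reactants: 8 tert-butyl (4R)-4-{[(4R)-4-benzyl-2-oxo-1,3-oxazolidin-3-yl]carbonyl}-3,3-dimethylhept-6-enoate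
Product: 9 tert-butyl (4R)-4-(hydroxymethyl)-3,3-dimethylhept-6-enoate
Conditions: LiBH4 (1.2 equiv), MeOH (1.1 equiv), Et2O, 0 °C; used directly
Reagents that add atoms: none
Why: Reductive removal of the auxiliary with LiBH4 attacks the exocyclic imide carbonyl and should leave the hindered tert-butyl ester untouched, without touching the stereocentre.

Step 5
Reactants: 9 tert-butyl (4R)-4-(hydroxymethyl)-3,3-dimethylhept-6-enoate; 10 methyl (triphenylphosphoranylidene)acetate
Product: 12 7-tert-butyl 1-methyl (2E,4S)-5,5-dimethyl-4-(prop-2-en-1-yl)hept-2-enedioate, via aldehyde 11 (not isolated)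
Conditions: IBX (1.5 equiv), 10 (1.5 equiv), DMSO, rt
Reagents that add atoms: methyl (triphenylphosphoranylidene)acetate 10, COC(=O)C=P(c1ccccc1)(c1ccccc1)c1ccccc1
Why: Tandem IBX oxidation and Wittig olefination traps the α-branched aldehyde as it forms with a non-basic stabilised ylide, which protects the α-stereocentre and gives the E-enoate.

Step 6
Reactants: 12 7-tert-butyl 1-methyl (2E,4S)-5,5-dimethyl-4-(prop-2-en-1-yl)hept-2-enedioate
Product: 13 7-tert-butyl 1-methyl (4R)-5,5-dimethyl-4-(prop-2-en-1-yl)heptanedioate
Conditions: Mg turnings (10 equiv), MeOH, 0 °C → rt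
Reagents that add atoms: none
Why: Dissolving-metal conjugate reduction (Mg in MeOH) saturates only the conjugated C=C and should leave the isolated terminal alkene and both esters intact.

Step 7
Reactants: 13 7-tert-butyl 1-methyl (4R)-5,5-dimethyl-4-(prop-2-en-1-yl)heptanedioate
Product: 14 (4R)-7-methoxy-3,3-dimethyl-7-oxo-4-(prop-2-en-1-yl)heptanoic acid
Conditions: CF3CO2H/CH2Cl2 (1:4), 0 °C → rt
Reagents that add atoms: none
Why: Acidolysis of the tert-butyl ester (E1 loss of isobutene) is run here, while the only alkene is a monosubstituted one that tolerates acid, so that the neopentyl arm is a carboxylate during the later enolate chemistry.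

Step 8
Reactants: 14 (4R)-7-methoxy-3,3-dimethyl-7-oxo-4-(prop-2-en-1-yl)heptanoic acid; 15 (4R)-3-acryloyl-4-phenyl-1,3-oxazolidin-2-one
Product: 16 (4R,6E)-4-(3-methoxy-3-oxopropyl)-3,3-dimethyl-8-oxo-8-[(4R)-2-oxo-4-phenyl-1,3-oxazolidin-3-yl]oct-6-enoic acid
Conditions: second-generation Hoveyda–Grubbs catalyst (5 mol%), 15 (3 equiv), CH2Cl2, 40 °C
Reagents that add atoms: (4R)-3-acryloyl-4-phenyl-1,3-oxazolidin-2-one 15, C=CC(=O)N1[C@H](c2ccccc2)COC1=O
Why: Olefin cross-metathesis between an unhindered terminal alkene and an electron-poor acryloyl imide should be E-selective, and it is run before any prenyl group is present so that no ring-closing metathesis can compete.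

Step 9
Reactants: 16 (4R,6E)-4-(3-methoxy-3-oxopropyl)-3,3-dimethyl-8-oxo-8-[(4R)-2-oxo-4-phenyl-1,3-oxazolidin-3-yl]oct-6-enoic acid; 17 isopropenylmagnesium bromide
Product: 18 (4R,6S)-4-(3-methoxy-3-oxopropyl)-3,3,7-trimethyl-6-{2-oxo-2-[(4R)-2-oxo-4-phenyl-1,3-oxazolidin-3-yl]ethyl}oct-7-enoic acid
Conditions: CH2=C(CH3)MgBr (4 equiv), CuBr·SMe2 (2 equiv), THF/Me2S, −78 → −20 °C
Reagents that add atoms: isopropenylmagnesium bromide 17, CC(=C)[Mg]Br
Why: Auxiliary-controlled conjugate addition of an alkenylcopper reagent to the magnesium-chelated syn-s-cis N-enoyl oxazolidinone occurs anti to the 4-phenyl group and so sets the isopropenyl-bearing centre (S) by reagent control, independent of the remote methine.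

Step 10
Reactants: 18 (4R,6S)-4-(3-methoxy-3-oxopropyl)-3,3,7-trimethyl-6-{2-oxo-2-[(4R)-2-oxo-4-phenyl-1,3-oxazolidin-3-yl]ethyl}oct-7-enoic acid; 19 prenyl bromide
Product: 21 diprenylated imide ester acid (one prenyl on each of the two α-carbons; both new centres as epimer mixtures), via trilithium bis-enolate 20 (not isolated)
Conditions: LiN(i-Pr)2 (3.2 equiv), THF, −78 °C; prenyl bromide (3 equiv), −78 → −30 °C
Reagents that add atoms: prenyl bromide 19, CC(C)=CCBr
Why: Double enolate C-alkylation works because LiN(i-Pr)2 at −78 °C forms the imide enolate and the ester enolate but does not α-metalate the lithium carboxylate of the neopentyl arm, and the configuration of the two new centres is irrelevant since both become ketene carbons.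

Step 11
Reactants: 21 diprenylated imide ester acid
Product: 23 triacid (2-prenyl-propanoic acid arm, 3,3-dimethylbutanoic acid arm, 3-isopropenyl-2-prenyl-butanoic acid arm on one CH; S at the methine; S at the isopropenyl CH), via diacid monoester 22 (not isolated)
Conditions: LiOH, 30% H2O2, THF/H2O, 0 °C; Na2SO3; then LiOH, MeOH/H2O, 50 °C; HCl to pH 2
Reagents that add atoms: hydrogen peroxide, OO; lithium hydroxide, [Li+].[OH-]
Why: Hydroperoxide cleavage of the hindered imide at its exocyclic carbonyl followed by saponification frees all three acids (and any prenyl ester formed in step 10), while the two defined stereocentres are β to carbonyls and cannot epimerise.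

Step 12
Reactants: 23 triacid
Product: 24 tripodal tris(acid chloride) (mixture of α-epimers; S at the methine; S at the isopropenyl CH)
Conditions: 1-chloro-N,N,2-trimethylprop-1-en-1-amine (3.6 equiv), CH2Cl2, 0 °C → rt; volatiles removed, used crude
Reagents that add atoms: 1-chloro-N,N,2-trimethylprop-1-en-1-amine, CC(C)=C(Cl)N(C)C
Why: Acid chloride formation with the α-chloroenamine (Ghosez reagent) is neutral and releases no HCl, so the prenyl and isopropenyl groups are not hydrochlorinated.

Step 13
Reactants: 24 tripodal tris(acid chloride)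
Product: 26 debenzoyl homoadamantane trione, via tris-ketene 25 (not isolated)
Conditions: 1,8-bis(dimethylamino)naphthalene (3.5 equiv), 4-pyrrolidinopyridine (0.3 equiv), PhMe, 60 °C; 24 added by syringe pump over 16 h to a final 1 mM
Reagents that add atoms: none
Why: Proposed new method: the three acyl chlorides lose HCl (4-pyrrolidinopyridine as acyl carrier and kinetic base, proton sponge as final base) to give tris-ketene 25; the catalyst adds to one ketene carbonyl to give an acylpyridinium enolate whose carbon attacks the carbonyl carbon of a second ketene, the resulting enolate attacks the third, and the last enolate displaces the catalyst from the acylpyridinium carbonyl, so three C(α)–C(=O) bonds form head to tail; the closest known reaction type is the base- or nucleophile-catalysed cyclotrimerisation of dialkylketenes to hexaalkylcyclohexane-1,3,5-triones, together with amine-catalysed ketene dimerisation through the same ammonium enolates. The first closure should join the CH2 arm and the CMe2 arm in a six-membered ring (6-exo-dig attack of an enolate carbon on a ketene C=O), the second takes in the long arm in a seven-membered ring (7-exo-dig), and the third is the 6-exo-trig acyl transfer that completes the trione and the cage; either sense of travel round the ring gives the same constitution. The two new quaternary centres and the new bridgehead C–H centre are fixed by the (S)-methine, because its three arms can cap the trione ring from one face only, and the α-epimers of 24 converge because those carbons are planar in 25; the isopropenyl-bearing centre is a spectator. The step needs C- over O-acylation, ring closure over oligomerisation, and no proton loss from the CH2-derived carbon while it lies between an acylpyridinium and a ketone: slow addition to 1 mM secures the intramolecular path, the enol-lactone from O-acylation is reopened by the catalyst so that the trione (whose only α-hydrogen sits at a bridgehead) is the sole sink, and proton sponge, whose conjugate acid is a poor proton shuttle, keeps proton transfer slow. The temperature stays at or below 60 °C so that no thermal ketene–alkene [2+2] cycloaddition onto the prenyl or isopropenyl groups competes.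

Step 14
Reactants: 26 debenzoyl homoadamantane trione; 27 benzoyl chloride
Product: 29 benzoyl homoadamantane trione, via bridgehead lithium compound 28 (not isolated)
Conditions: lithium 2,2,6,6-tetramethylpiperidide (1.3 equiv), THF, −78 °C; PhCOCl (2 equiv), −78 → −20 °C
Reagents that add atoms: benzoyl chloride 27, O=C(Cl)c1ccccc1
Why: Bridgehead lithiation and acylation: the only α-hydrogen of 26 is the bridgehead C–H between two carbonyls, which the hindered amide removes to a cage-locked carbanion that can only be C-benzoylated, with retention.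

Step 15
Reactants: 29 benzoyl homoadamantane trione
Product: 30 CNP0215795.1 (target)
Conditions: Mn(dpm)3 (0.2 equiv), PhSiH3 (1.2 equiv, slow addition), O2 (1 atm), CH2Cl2/i-PrOH, −10 °C
Reagents that add atoms: dioxygen, O=O
Why: Metal-hydride hydrogen-atom-transfer hydroperoxidation (Mukaiyama–Isayama type) run as a cascade: H-atom transfer to the less hindered isopropenyl CH2 gives a tertiary radical, O2 trapping gives a peroxyl radical held gauche to the neighbouring prenyl group on the cage, 7-exo-trig closure forms the 1,2-dioxepane, and a second O2 trapping with reduction gives the hydroperoxide; the new C–O centre (S) is set under substrate control and its sense is an expectation, not a certainty.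

**Compound list**

1 | 3,3-dimethylglutaric anhydride (4,4-dimethyloxane-2,6-dione) | CC1(C)CC(=O)OC(=O)C1 | starting material
2 | 5-tert-butoxy-3,3-dimethyl-5-oxopentanoic acid | CC(C)(C)OC(=O)CC(C)(C)CC(O)=O | intermediate
3 | (4R)-4-benzyl-1,3-oxazolidin-2-one | O=C1N[C@H](Cc2ccccc2)CO1 | starting material
4 | mixed anhydride of 2 and pivalic acid | CC(C)(C)OC(=O)CC(C)(C)CC(=O)OC(=O)C(C)(C)C | intermediate
5 | tert-butyl 5-[(4R)-4-benzyl-2-oxo-1,3-oxazolidin-3-yl]-3,3-dimethyl-5-oxopentanoate | CC(C)(C)OC(=O)CC(C)(C)CC(=O)N1[C@H](Cc2ccccc2)COC1=O | intermediate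
6 | allyl iodide (3-iodoprop-1-ene) | C=CCI | starting material
7 | sodium Z-enolate of 5 | [Na+].CC(C)(C)OC(=O)CC(C)(C)/C=C(\[O-])N1[C@H](Cc2ccccc2)COC1=O | intermediate
8 | tert-butyl (4R)-4-{[(4R)-4-benzyl-2-oxo-1,3-oxazolidin-3-yl]carbonyl}-3,3-dimethylhept-6-enoate | CC(C)(C)OC(=O)CC(C)(C)[C@@H](CC=C)C(=O)N1[C@H](Cc2ccccc2)COC1=O | intermediate
9 | tert-butyl (4R)-4-(hydroxymethyl)-3,3-dimethylhept-6-enoate | CC(C)(C)OC(=O)CC(C)(C)[C@@H](CC=C)CO | intermediate
10 | methyl (triphenylphosphoranylidene)acetate | COC(=O)C=P(c1ccccc1)(c1ccccc1)c1ccccc1 | starting material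
11 | tert-butyl (4R)-4-formyl-3,3-dimethylhept-6-enoate | CC(C)(C)OC(=O)CC(C)(C)[C@@H](CC=C)C=O | intermediate
12 | 7-tert-butyl 1-methyl (2E,4S)-5,5-dimethyl-4-(prop-2-en-1-yl)hept-2-enedioate | CC(C)(C)OC(=O)CC(C)(C)[C@@H](CC=C)/C=C/C(=O)OC | intermediate
13 | 7-tert-butyl 1-methyl (4R)-5,5-dimethyl-4-(prop-2-en-1-yl)heptanedioate | CC(C)(C)OC(=O)CC(C)(C)[C@@H](CC=C)CCC(=O)OC | intermediate
14 | (4R)-7-methoxy-3,3-dimethyl-7-oxo-4-(prop-2-en-1-yl)heptanoic acid | OC(=O)CC(C)(C)[C@@H](CC=C)CCC(=O)OC | intermediate
15 | (4R)-3-acryloyl-4-phenyl-1,3-oxazolidin-2-one | C=CC(=O)N1[C@H](c2ccccc2)COC1=O | starting material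
16 | (4R,6E)-4-(3-methoxy-3-oxopropyl)-3,3-dimethyl-8-oxo-8-[(4R)-2-oxo-4-phenyl-1,3-oxazolidin-3-yl]oct-6-enoic acid | OC(=O)CC(C)(C)[C@@H](C/C=C/C(=O)N1[C@H](c2ccccc2)COC1=O)CCC(=O)OC | intermediate
17 | isopropenylmagnesium bromide | CC(=C)[Mg]Br | starting material
18 | (4R,6S)-4-(3-methoxy-3-oxopropyl)-3,3,7-trimethyl-6-{2-oxo-2-[(4R)-2-oxo-4-phenyl-1,3-oxazolidin-3-yl]ethyl}oct-7-enoic acid | OC(=O)CC(C)(C)[C@@H](C[C@H](C(C)=C)CC(=O)N1[C@H](c2ccccc2)COC1=O)CCC(=O)OC | intermediate
19 | prenyl bromide (1-bromo-3-methylbut-2-ene) | CC(C)=CCBr | starting material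
20 | trilithium salt of 18 (carboxylate, imide enolate, ester enolate) | [Li+].[Li+].[Li+].[O-]C(=O)CC(C)(C)[C@@H](C[C@H](C(C)=C)C=C([O-])N1[C@H](c2ccccc2)COC1=O)CC=C([O-])OC | intermediate
21 | diprenylated imide ester acid: 18 with one prenyl on the CH2 next to the imide carbonyl and one on the CH2 next to the ester carbonyl (epimer mixtures there; S at the methine; S at the isopropenyl CH) | OC(=O)CC(C)(C)[C@@H](C[C@H](C(C)=C)C(CC=C(C)C)C(=O)N1[C@H](c2ccccc2)COC1=O)CC(CC=C(C)C)C(=O)OC | intermediate
22 | diacid monoester: 21 with the imide cleaved to CO2H | OC(=O)CC(C)(C)[C@@H](C[C@H](C(C)=C)C(CC=C(C)C)C(O)=O)CC(CC=C(C)C)C(=O)OC | intermediate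
23 | triacid: CH (S) bearing CH2CH(prenyl)CO2H, C(CH3)2CH2CO2H and CH2–CH(isopropenyl)(S)–CH(prenyl)CO2H; α-carbons as epimer mixtures | OC(=O)C(CC=C(C)C)C[C@@H](C(C)(C)CC(O)=O)C[C@H](C(C)=C)C(CC=C(C)C)C(O)=O | intermediate
24 | tripodal tris(acid chloride) of 23 | ClC(=O)C(CC=C(C)C)C[C@@H](C(C)(C)CC(Cl)=O)C[C@H](C(C)=C)C(CC=C(C)C)C(Cl)=O | intermediate
25 | tris-ketene from 24 (two dialkylketenes, one monoalkylketene; both stereocentres unchanged) | O=C=C(CC=C(C)C)C[C@@H](C(C)(C)C=C=O)C[C@H](C(C)=C)C(CC=C(C)C)=C=O | intermediate
26 | debenzoyl homoadamantane trione: cyclohexane-1,3,5-trione whose α-carbons (prenyl; H; prenyl) are bridged to one CH by CH2, C(CH3)2 and CH(isopropenyl)–CH2, all three arms on one face | CC(C)=CC[C@]12C[C@@H]3C[C@H](C(C)=C)[C@](CC=C(C)C)(C1=O)C(=O)[C@H](C2=O)C3(C)C | intermediate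
27 | benzoyl chloride | O=C(Cl)c1ccccc1 | starting material
28 | bridgehead lithium derivative of 26 (Li in place of the bridgehead H between the two carbonyls) | CC(C)=CC[C@]12C[C@@H]3C[C@H](C(C)=C)[C@](CC=C(C)C)(C1=O)C(=O)[C@]([Li])(C2=O)C3(C)C | intermediate
29 | benzoyl homoadamantane trione: 26 with benzoyl at that bridgehead, configuration retained | CC(C)=CC[C@]12C[C@@H]3C[C@H](C(C)=C)[C@](CC=C(C)C)(C1=O)C(=O)[C@](C(=O)c1ccccc1)(C2=O)C3(C)C | intermediate
30 | CNP0215795.1: 29 in which the isopropenyl carbon and the CH of the neighbouring prenyl group are joined by O–O into a 1,2-dioxepane, the former prenyl terminus carrying C(CH3)2OOH; new CH–O centre S | CC(C)=CC[C@]12C[C@@H]3C[C@@H]4C(C)(C)OO[C@H](C(C)(C)OO)C[C@@]4(C1=O)C(=O)[C@](C(=O)c1ccccc1)(C2=O)C3(C)C | target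

**Count**

Total step count: 15. Longest linear sequence: 15 steps (1 → 30); all partners are taken as commercial.

**Steps most likely to fail**

1. Step 13 (new method). What may go wrong: the ammonium enolates may close on oxygen and rest as enol-lactone dimers, react between molecules, or lose the proton of the CH2-derived carbon while it lies between the acylpyridinium and a ketone, which stops the relay. The fallback uses stepwise, known enolate chemistry, sets out from 18 (before the prenyl groups are on) and comes back at 26.
   Methanolysis of the imide (MeOMgBr, MeOH) and methylation of the acid (TMSCHN2) should give the trimethyl ester F1. A Dieckmann condensation under thermodynamic control (KOt-Bu, THF) should close the six-membered ring through the unhindered α-carbon onto the neopentyl ester, giving the cyclic β-keto ester F2. C-Prenylation (K2CO3, prenyl bromide, acetone), expected axial and trans to the side chain, gives the quaternary keto ester F3. The ketone, enolisable on one side only, is masked as the silyl enol ether F4 (TBSOTf, Et3N). A second Dieckmann condensation of the remaining ester enolate (LiN(i-Pr)2, THF) onto the quaternary ester gives the bicyclic β-keto ester F5, and C-prenylation from the convex face gives the diprenyl keto ester F6. Anhydrous fluoride (TBAF, THF) then frees the ketone enolate, which closes the cage by Claisen acylation onto the last ester to give 26. The price is that the two quaternary centres are then set by substrate-controlled alkylations and no longer converge.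

2. Step 15. What may go wrong: reduction of the first peroxyl radical before the seven-membered ring closes, hydrogen-atom transfer to a prenyl group, over-reduction of the hydroperoxide, or poor facial selectivity at the new C–O carbon. The fallback separates the two events, sets out from 29 and comes back at 30.
   Co(thd)2 (cat.), Et3SiH and O2 in 1,2-dichloroethane should silylperoxidise only the isopropenyl group, giving the tertiary triethylsilyl peroxide F7. HCl (cat.) in MeOH gives the unsaturated hydroperoxide F8. A metal-free peroxyl radical chain (di-tert-butyl hyponitrite, O2, benzene, 35 °C) then closes the dioxepane and installs the hydroperoxide to give 30. In this chain the peroxyl radical is not reduced by a metal, so a slow ring closure can still compete.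

3. Step 14. What may go wrong: sluggish acylation of the hindered bridgehead carbanion, with proton return on work-up. The fallback sets out from 26 and comes back at 29.
   The lithiated cage is quenched with the small electrophile I2 to give the bridgehead iodide F9. Iodine–magnesium exchange (i-PrMgCl·LiCl, THF, −78 °C) and addition to benzaldehyde give the bridgehead carbinol F10. Dess–Martin oxidation then gives 29.

Further compounds
F1 | step 13 | trimethyl ester of 18 (imide and acid both as CO2Me; no prenyl groups) | COC(=O)CC(C)(C)[C@@H](C[C@H](C(C)=C)CC(=O)OC)CCC(=O)OC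
F2 | step 13 | methyl 2-oxocyclohexane-1-carboxylate with 4,4-dimethyl and the ester side chain CH2–CH(isopropenyl)–CH2CO2Me at C5 | COC(=O)C1C[C@H](C[C@H](C(C)=C)CC(=O)OC)C(C)(C)CC1=O
F3 | step 13 | F2 with prenyl at C1 (quaternary; prenyl trans to the side chain) | COC(=O)[C@]1(CC=C(C)C)C[C@H](C[C@H](C(C)=C)CC(=O)OC)C(C)(C)CC1=O
F4 | step 13 | tert-butyldimethylsilyl enol ether of the ketone of F3 | COC(=O)[C@]1(CC=C(C)C)C[C@H](C[C@H](C(C)=C)CC(=O)OC)C(C)(C)C=C1O[Si](C)(C)C(C)(C)C
F5 | step 13 | bicyclic β-keto ester from the second Dieckmann closure (seven-membered ring; silyl enol ether kept) | COC(=O)C1C(=O)[C@]2(CC=C(C)C)C[C@H](C[C@@H]1C(C)=C)C(C)(C)C=C2O[Si](C)(C)C(C)(C)C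
F6 | step 13 | F5 with prenyl on the β-keto ester carbon (quaternary) | COC(=O)[C@@]1(CC=C(C)C)C(=O)[C@]2(CC=C(C)C)C[C@H](C[C@@H]1C(C)=C)C(C)(C)C=C2O[Si](C)(C)C(C)(C)C
F7 | step 15 | 29 with the isopropenyl group converted to C(CH3)2–OO–SiEt3 | CC(C)=CC[C@]12C[C@@H]3C[C@H](C(C)(C)OO[Si](CC)(CC)CC)[C@](CC=C(C)C)(C1=O)C(=O)[C@](C(=O)c1ccccc1)(C2=O)C3(C)C
F8 | step 15 | 29 with the isopropenyl group converted to C(CH3)2–OOH | CC(C)=CC[C@]12C[C@@H]3C[C@H](C(C)(C)OO)[C@](CC=C(C)C)(C1=O)C(=O)[C@](C(=O)c1ccccc1)(C2=O)C3(C)C
F9 | step 14 | bridgehead iodide of 26 | CC(C)=CC[C@]12C[C@@H]3C[C@H](C(C)=C)[C@](CC=C(C)C)(C1=O)C(=O)[C@](I)(C2=O)C3(C)C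
F10 | step 14 | bridgehead hydroxy(phenyl)methyl derivative of 26 (carbinol epimers) | CC(C)=CC[C@]12C[C@@H]3C[C@H](C(C)=C)[C@](CC=C(C)C)(C1=O)C(=O)[C@](C(O)c1ccccc1)(C2=O)C3(C)C
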